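The chlorinated isoflavone half is disconnected across its pyranone ring C at C3–C4, C2–O1 and O1–C8a. On ring A the C8 chlorine lies between O1 and the C7 oxygen. This contiguous pattern is bought as 3-chloro-2,4-difluorobenzoyl chloride: its fluorines, ortho and para to the acyl carbon that becomes C4, are set up for displacement, while the meta chlorine is inert. In one operation a β-morpholinostyrene that already carries the benzyl/methyl-protected diaryl ether is C-acylated, its amine is exchanged for oxygen, and ring C is closed by loss of fluoride. The surviving C7 fluoride then becomes the hydroxyl, and the genistein chromone is grown on the unmasked phenol next to the ether oxygen.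

Key step: step 7

Remarks on the chemistry:
- Ring labels: in the chlorinated chromone, ring A is the benzo ring, ring C the pyranone and ring B the para-phenylene. In the genistein half, ring D is the benzo ring, ring E the pyranone and ring F the 4-hydroxyphenyl group.
- The target has no stereocentre. Enol ether 7 is used as an E/Z mixture, and 12 and 13 are drawn without defined double-bond geometry, because all isomers converge on the same product.
- BF3·Et2O in step 10 serves as the reaction medium.

Step 1
Reactants: 1 4,6-dimethoxysalicylaldehyde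
Product: 2 2-(benzyloxy)-4,6-dimethoxybenzaldehyde
Conditions: BnBr, K2CO3, DMF, 60 °C
Reagents that add atoms: benzyl bromide, BrCc1ccccc1
Why: Williamson O-alkylation of the phenoxide, with gentle heating to overcome the hydrogen bond between the hydroxyl and the formyl group; this marks the oxygen that later becomes O1 of ring E.

Step 2
Reactants: 2 2-(benzyloxy)-4,6-dimethoxybenzaldehyde
Product: 4 2-(benzyloxy)-4,6-dimethoxyphenol, via aryl formate 3 (not isolated)
Conditions: mCPBA, CH2Cl2, 0 °C to rt; then K2CO3, MeOH, rt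
Reagents that add atoms: 3-chloroperoxybenzoic acid, O=C(OO)c1cccc(Cl)c1
Why: Dakin-type Baeyer–Villiger oxidation, in which the very electron-rich trialkoxyaryl group migrates in the Criegee adduct to give the aryl formate, which methanolysis cleaves to the phenol.

Step 3
Reactants: 4 2-(benzyloxy)-4,6-dimethoxyphenol; 5 4-fluorobenzaldehyde
Product: 6 4-[2-(benzyloxy)-4,6-dimethoxyphenoxy]benzaldehyde
Conditions: K2CO3, DMF, 120 °C, N2
Reagents that add atoms: none
Why: SNAr diaryl ether formation, in which the para formyl group stabilises the Meisenheimer adduct, a reaction that tolerates 2,6-disubstituted phenoxides; inert gas protects the electron-rich phenoxide from air.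

Step 4
Reactants: 6 4-[2-(benzyloxy)-4,6-dimethoxyphenoxy]benzaldehyde
Product: 7 1-(benzyloxy)-3,5-dimethoxy-2-[4-(2-methoxyethenyl)phenoxy]benzene (E/Z mixture)
Conditions: Ph3P(CH2OMe)Cl, KOtBu, THF, 0 °C to rt
Reagents that add atoms: (methoxymethyl)triphenylphosphonium chloride, COC[P+](c1ccccc1)(c1ccccc1)c1ccccc1.[Cl-]
Why: Wittig methoxymethylenation of a non-enolisable aryl aldehyde adds the carbon that becomes C2 of ring C; both enol ether isomers hydrolyse to the same aldehyde.

Step 5
Reactants: 7 1-(benzyloxy)-3,5-dimethoxy-2-[4-(2-methoxyethenyl)phenoxy]benzene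
Product: 9 4-[(E)-2-{4-[2-(benzyloxy)-4,6-dimethoxyphenoxy]phenyl}ethenyl]morpholine, via arylacetaldehyde 8 (not isolated)
Conditions: 2 M aq. HCl, THF, 50 °C; then morpholine, MgSO4, toluene, rt (crude aldehyde used at once)
Reagents that add atoms: morpholine, C1COCCN1
Why: Enol ether hydrolysis followed by enamine condensation, driven by conjugation of the enamine with ring B, which also makes the E isomer the thermodynamic product; the self-condensing arylacetaldehyde is never stored.

Step 6
Reactants: 10 3-chloro-2,4-difluorobenzoic acid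
Product: 11 3-chloro-2,4-difluorobenzoyl chloride
Conditions: SOCl2, cat. DMF, toluene, 80 °C; evaporate
Reagents that add atoms: thionyl chloride, O=S(Cl)Cl
Why: Standard acid chloride formation through the chlorosulfite with Vilsmeier-type catalysis; the ring halogens are untouched.

Step 7
Reactants: 9 4-[(E)-2-{4-[2-(benzyloxy)-4,6-dimethoxyphenoxy]phenyl}ethenyl]morpholine; 11 3-chloro-2,4-difluorobenzoyl chloride
Product: 14 3-{4-[2-(benzyloxy)-4,6-dimethoxyphenoxy]phenyl}-8-chloro-7-fluorochromen-4-one, via morpholino enaminone 12 (not isolated), via hydroxymethylene ketone 13 (not isolated)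
Conditions: Et3N, toluene, 0 to 50 °C; then 1 M aq. HCl, THF, rt to 40 °C, phase separation; then K2CO3, DMF, 60 °C
Reagents that add atoms: water, O
Why: The β-carbon of the enamine, which is the carbon carrying the aryl group, adds to the acid chloride in a Stork-type C-acylation (Et3N takes up HCl) and gives the vinylogous amide 12 with the C3–C4 bond in place. Dilute aqueous acid then exchanges the amine for oxygen from water by addition–elimination at the aminomethylene carbon (C2–O1 bond) and carries morpholine away as its salt, so that no amine is left to attack the C7 fluoride. With K2CO3 in DMF the enolate oxygen of 13 adds to the fluorine-bearing carbon ortho to the ketone and fluoride leaves from a Meisenheimer adduct that the ketone stabilises (O1–C8a bond); ring C closes in this six-membered addition–elimination, formally a 6-exo-trig attack on the arene carbon. The closest known chemistry is the acylation, amine exchange and fluoride displacement sequence of fluoroquinolone manufacture and the base-induced closure of 2-fluoroaryl 1,3-dicarbonyl compounds to chromones. No stereocentre is formed. The step needs displacement of the ortho fluoride only, and the substrate secures this because the para fluoride cannot be reached by the tethered oxygen and the chlorine is meta to the carbonyl and therefore unactivated.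

Step 8
Reactants: 14 3-{4-[2-(benzyloxy)-4,6-dimethoxyphenoxy]phenyl}-8-chloro-7-fluorochromen-4-one
Product: 16 3-{4-[2-(benzyloxy)-4,6-dimethoxyphenoxy]phenyl}-8-chloro-7-hydroxychromen-4-one, via O-aryl acetohydroxamate 15 (not isolated)
Conditions: acetohydroxamic acid, K2CO3, DMSO, 80 °C; aq. HCl work-up
Reagents that add atoms: acetohydroxamic acid, CC(=O)NO
Why: SNAr of the hydroxamate oxygen at C7, which is para to the C4 carbonyl, followed by Lossen-type fragmentation of the O-aryl hydroxamate, should release the phenoxide, whose charge then protects ring C from further nucleophilic attack; the C8 chlorine is meta to the carbonyl and stays.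

Step 9
Reactants: 16 3-{4-[2-(benzyloxy)-4,6-dimethoxyphenoxy]phenyl}-8-chloro-7-hydroxychromen-4-one
Product: 17 8-chloro-7-hydroxy-3-[4-(2-hydroxy-4,6-dimethoxyphenoxy)phenyl]chromen-4-one
Conditions: BCl3, pentamethylbenzene, CH2Cl2, −78 to −40 °C; MeOH quench
Reagents that add atoms: none
Why: Lewis acid debenzylation with a cation scavenger: at low temperature BCl3 cleaves the benzyl ether but not the methyl ethers, the diaryl ether or the aryl chloride (which hydrogenolysis would endanger), and pentamethylbenzene traps the benzyl cation before it can alkylate ring D in a Friedel–Crafts reaction.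

Step 10
Reactants: 17 8-chloro-7-hydroxy-3-[4-(2-hydroxy-4,6-dimethoxyphenoxy)phenyl]chromen-4-one; 18 4-methoxyphenylacetic acid
Product: 20 8-[4-(8-chloro-7-hydroxy-4-oxochromen-3-yl)phenoxy]-5,7-dimethoxy-3-(4-methoxyphenyl)chromen-4-one, via deoxybenzoin 19 (not isolated)
Conditions: BF3·Et2O, 85 °C; then DMF, MsCl, 70 °C; aq. NaOAc work-up
Reagents that add atoms: N,N-dimethylformamide, CN(C)C=O
Why: Friedel–Crafts/Fries-type C-acylation of the free phenol is funnelled to the ortho-hydroxy ketone by its BF2 chelate (the other open carbon, between the two methoxy groups, offers no chelate, and ring A is deactivated), after which the Vilsmeier-type reagent from DMF and MsCl formylates the activated methylene and the phenol oxygen closes ring E with loss of dimethylamine; this is the established one-pot route from phenols to isoflavones, and free phenols such as C7-OH survive it.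

Step 11
Reactants: 20 8-[4-(8-chloro-7-hydroxy-4-oxochromen-3-yl)phenoxy]-5,7-dimethoxy-3-(4-methoxyphenyl)chromen-4-one
Product: 21 bisoflavolin H, 8-[4-(8-chloro-7-hydroxy-4-oxochromen-3-yl)phenoxy]-5,7-dihydroxy-3-(4-hydroxyphenyl)chromen-4-one
Conditions: BBr3 (excess), CH2Cl2, −78 °C to rt; MeOH then water
Reagents that add atoms: none
Why: Lewis acid cleavage of the three aryl methyl ethers by SN2 attack of bromide on the boron-bound methoxy groups; the diaryl ether offers no sp3 carbon for bromide, and the aryl chloride and both chromones are inert to BBr3.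

Compound list
1 | 4,6-dimethoxysalicylaldehyde | O=Cc1c(O)cc(OC)cc1OC | starting material
2 | 2-(benzyloxy)-4,6-dimethoxybenzaldehyde | O=Cc1c(OCc2ccccc2)cc(OC)cc1OC | intermediate
3 | 2-(benzyloxy)-4,6-dimethoxyphenyl formate (aryl formate; not isolated) | O=COc1c(OCc2ccccc2)cc(OC)cc1OC | intermediate
4 | 2-(benzyloxy)-4,6-dimethoxyphenol | Oc1c(OCc2ccccc2)cc(OC)cc1OC | intermediate
5 | 4-fluorobenzaldehyde | O=Cc1ccc(F)cc1 | starting material
6 | 4-[2-(benzyloxy)-4,6-dimethoxyphenoxy]benzaldehyde | O=Cc1ccc(Oc2c(OCc3ccccc3)cc(OC)cc2OC)cc1 | intermediate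
7 | 1-(benzyloxy)-3,5-dimethoxy-2-[4-(2-methoxyethenyl)phenoxy]benzene (E/Z mixture) | COC=Cc1ccc(Oc2c(OCc3ccccc3)cc(OC)cc2OC)cc1 | intermediate
8 | {4-[2-(benzyloxy)-4,6-dimethoxyphenoxy]phenyl}acetaldehyde (arylacetaldehyde; not isolated) | O=CCc1ccc(Oc2c(OCc3ccccc3)cc(OC)cc2OC)cc1 | intermediate
9 | 4-[(E)-2-{4-[2-(benzyloxy)-4,6-dimethoxyphenoxy]phenyl}ethenyl]morpholine | COc1cc(OC)c(Oc2ccc(/C=C/N3CCOCC3)cc2)c(OCc2ccccc2)c1 | intermediate
10 | 3-chloro-2,4-difluorobenzoic acid | O=C(O)c1ccc(F)c(Cl)c1F | starting material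
11 | 3-chloro-2,4-difluorobenzoyl chloride | O=C(Cl)c1ccc(F)c(Cl)c1F | intermediate
12 | 2-{4-[2-(benzyloxy)-4,6-dimethoxyphenoxy]phenyl}-1-(3-chloro-2,4-difluorophenyl)-3-(morpholin-4-yl)prop-2-en-1-one (morpholino enaminone; not isolated) | O=C(C(=CN1CCOCC1)c1ccc(Oc2c(OCc3ccccc3)cc(OC)cc2OC)cc1)c1ccc(F)c(Cl)c1F | intermediate
13 | 2-{4-[2-(benzyloxy)-4,6-dimethoxyphenoxy]phenyl}-1-(3-chloro-2,4-difluorophenyl)-3-hydroxyprop-2-en-1-one (hydroxymethylene ketone, enol form of the α-formyl ketone; not isolated) | OC=C(c1ccc(Oc2c(OCc3ccccc3)cc(OC)cc2OC)cc1)C(=O)c1ccc(F)c(Cl)c1F | intermediate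
14 | 3-{4-[2-(benzyloxy)-4,6-dimethoxyphenoxy]phenyl}-8-chloro-7-fluorochromen-4-one | O=c1c(-c2ccc(Oc3c(OCc4ccccc4)cc(OC)cc3OC)cc2)coc2c(Cl)c(F)ccc12 | intermediate
15 | N-[(3-{4-[2-(benzyloxy)-4,6-dimethoxyphenoxy]phenyl}-8-chloro-4-oxochromen-7-yl)oxy]acetamide (O-aryl acetohydroxamate; not isolated) | CC(=O)NOc1ccc2c(=O)c(-c3ccc(Oc4c(OCc5ccccc5)cc(OC)cc4OC)cc3)coc2c1Cl | intermediate
16 | 3-{4-[2-(benzyloxy)-4,6-dimethoxyphenoxy]phenyl}-8-chloro-7-hydroxychromen-4-one | O=c1c(-c2ccc(Oc3c(OCc4ccccc4)cc(OC)cc3OC)cc2)coc2c(Cl)c(O)ccc12 | intermediate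
17 | 8-chloro-7-hydroxy-3-[4-(2-hydroxy-4,6-dimethoxyphenoxy)phenyl]chromen-4-one | O=c1c(-c2ccc(Oc3c(O)cc(OC)cc3OC)cc2)coc2c(Cl)c(O)ccc12 | intermediate
18 | 4-methoxyphenylacetic acid | COc1ccc(CC(=O)O)cc1 | starting material
19 | 8-chloro-7-hydroxy-3-(4-{2-hydroxy-4,6-dimethoxy-3-[(4-methoxyphenyl)acetyl]phenoxy}phenyl)chromen-4-one (deoxybenzoin; not isolated) | O=c1c(-c2ccc(Oc3c(O)c(C(=O)Cc4ccc(OC)cc4)c(OC)cc3OC)cc2)coc2c(Cl)c(O)ccc12 | intermediate
20 | 8-[4-(8-chloro-7-hydroxy-4-oxochromen-3-yl)phenoxy]-5,7-dimethoxy-3-(4-methoxyphenyl)chromen-4-one | O=c1c(-c2ccc(Oc3c(OC)cc(OC)c4c(=O)c(-c5ccc(OC)cc5)coc34)cc2)coc2c(Cl)c(O)ccc12 | intermediate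
21 | bisoflavolin H, 8-[4-(8-chloro-7-hydroxy-4-oxochromen-3-yl)phenoxy]-5,7-dihydroxy-3-(4-hydroxyphenyl)chromen-4-one | O=c1c(-c2ccc(Oc3c(O)cc(O)c4c(=O)c(-c5ccc(O)cc5)coc34)cc2)coc2c(Cl)c(O)ccc12 | target

Total step count: 11.
Longest linear sequence: 10 steps (1 to 21 through steps 1–5 and 7–11); step 6 is a one-step side branch.

Steps most likely to fail

Step 7. C-acylation at the hindered, aryl-conjugated enamine carbon may be slow, so that N-acylation and hydrolysis return the aldehyde. The hydroxymethylene ketone may also lose its formyl group by retro-Claisen cleavage before the ring closes. The fallback sets out from 6 (with 11) and returns at 14; it forms the C3–C4 bond by ketone synthesis and brings in C2 afterwards. Aldehyde 6 is reduced with NaBH4 in MeOH to {4-[2-(benzyloxy)-4,6-dimethoxyphenoxy]phenyl}methanol F1. MsCl, Et3N and LiCl in THF convert it into the benzylic chloride 1-(benzyloxy)-2-[4-(chloromethyl)phenoxy]-3,5-dimethoxybenzene F2. Zinc dust with LiCl in THF inserts to give the benzylzinc chloride F3. Acylation of F3 with 11 under Pd(PPh3)4 catalysis (zerovalent palladium, Negishi-type ketone synthesis) gives the deoxybenzoin 2-{4-[2-(benzyloxy)-4,6-dimethoxyphenoxy]phenyl}-1-(3-chloro-2,4-difluorophenyl)ethanone F4. Condensation with DMF dimethyl acetal in toluene at 90 °C gives the dimethylamino enaminone F5. Dilute aqueous HCl converts F5 into 13, and K2CO3 in DMF closes 13 to 14 as in the main route.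

Step 10. Acylation may take place at the ring carbon between the two methoxy groups (para to the hydroxyl) and not ortho to the hydroxyl, or it may stall because the Lewis acid is bound by the many basic sites of the substrate. The fallback sets out from 17 and returns at 20; it delivers the acyl group through a boron tether. Phenol 17 is treated with BCl3, then with 4-methoxyphenylacetonitrile and AlCl3 in CH2Cl2, kept at 0 °C to room temperature so that the methyl ethers are not touched (Sugasawa-type ortho-acylation through the aryloxydichloroborane). This should give the ketimine 8-chloro-7-hydroxy-3-(4-{2-hydroxy-3-[2-(4-methoxyphenyl)ethanimidoyl]-4,6-dimethoxyphenoxy}phenyl)chromen-4-one F7 as its boron chelate. Warm 2 M HCl hydrolyses F7 to deoxybenzoin 19, which is isolated here. Ring E is then closed with BF3·Et2O, DMF and MsCl as in the main route to give 20.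

Step 8. The oxygen nucleophile may add at C2 and open ring C during the long heating, or the N–O fragmentation of the O-aryl hydroxamate may stall. The fallback sets out from 14 and returns at 17; the oxygen arrives as an ether and is unveiled together with the other phenol. Sodium benzyloxide (BnOH, NaH, THF, 0 °C) displaces the C7 fluoride to give 7-(benzyloxy)-3-{4-[2-(benzyloxy)-4,6-dimethoxyphenoxy]phenyl}-8-chlorochromen-4-one F6. Any adduct at C2 should reclose on acidification. The BCl3 and pentamethylbenzene conditions of step 9 then remove both benzyl groups and give 17 directly.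

Further compounds
F1 | step 7 | {4-[2-(benzyloxy)-4,6-dimethoxyphenoxy]phenyl}methanol | OCc1ccc(Oc2c(OCc3ccccc3)cc(OC)cc2OC)cc1
F2 | step 7 | 1-(benzyloxy)-2-[4-(chloromethyl)phenoxy]-3,5-dimethoxybenzene | ClCc1ccc(Oc2c(OCc3ccccc3)cc(OC)cc2OC)cc1
F3 | step 7 | {4-[2-(benzyloxy)-4,6-dimethoxyphenoxy]benzyl}zinc chloride | Cl[Zn]Cc1ccc(Oc2c(OCc3ccccc3)cc(OC)cc2OC)cc1
F4 | step 7 | 2-{4-[2-(benzyloxy)-4,6-dimethoxyphenoxy]phenyl}-1-(3-chloro-2,4-difluorophenyl)ethanone | O=C(Cc1ccc(Oc2c(OCc3ccccc3)cc(OC)cc2OC)cc1)c1ccc(F)c(Cl)c1F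
F5 | step 7 | 2-{4-[2-(benzyloxy)-4,6-dimethoxyphenoxy]phenyl}-1-(3-chloro-2,4-difluorophenyl)-3-(dimethylamino)prop-2-en-1-one | CN(C)C=C(c1ccc(Oc2c(OCc3ccccc3)cc(OC)cc2OC)cc1)C(=O)c1ccc(F)c(Cl)c1F
F6 | step 8 | 7-(benzyloxy)-3-{4-[2-(benzyloxy)-4,6-dimethoxyphenoxy]phenyl}-8-chlorochromen-4-one | O=c1c(-c2ccc(Oc3c(OCc4ccccc4)cc(OC)cc3OC)cc2)coc2c(Cl)c(OCc3ccccc3)ccc12
F7 | step 10 | 8-chloro-7-hydroxy-3-(4-{2-hydroxy-3-[2-(4-methoxyphenyl)ethanimidoyl]-4,6-dimethoxyphenoxy}phenyl)chromen-4-one | N=C(Cc1ccc(OC)cc1)c1c(OC)cc(OC)c(Oc2ccc(-c3coc4c(Cl)c(O)ccc4c3=O)cc2)c1O
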